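Slowness showed early in the larch run: monomer in chains read 17.2% at 30.0 s and 17.1% at 90.0 s. Free monomer still read 32.9% at 90.0 s, so I took the stall to mean the growing ends had died.

| setting | larch | alder | flask |
|---|---|---|---|
| free monomer | 0.49 M | 0.49 M | 0.49 M |
| transfer agent | 0.049 M | 0.049 M | 0.0490 M |
| protic impurity | 0.245 M | 0.245 M | 0.245 M |
| pre-initiator | 0.7 mol% | 1.1 mol% | 0.5 mol% |
| remark | run made earlier | run made earlier |  |
| time |  |  | 2.0 min |

| run | time / s | monomer in chains / % | free monomer / % |
|---|---|---|---|
| larch | 10.0 | 12.8 | 42.7 |
| larch | 20.0 | 15.6 | 37.5 |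
| larch | 30.0 | 17.2 | 34.5 |
| larch | 50.0 | 16.8 | 35.0 |
| larch | 80.0 | 14.7 | 31.5 |
| larch | 90.0 | 17.1 | 32.9 |
| alder | 10.0 | 17.0 | 37.1 |
| alder | 20.0 | 23.9 | 29.1 |
| alder | 30.0 | 23.0 | 25.7 |
| alder | 50.0 | 23.6 | 26.3 |
| alder | 80.0 | 24.4 | 27.2 |
| alder | 90.0 | 23.6 | 24.8 |

(readings scatter by 1 percentage point)

1. average number of monomer units in a chain (chains begun, living or dead) at 2.0 min
2. part of the free monomer that has reacted at 2.0 min

- the average divides the monomer in chains by the number of chains begun, living and dead together
- the earlier runs do not show the number of chains; that part of a forecast is a guess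

My rule of thumb was one chain per pre-initiator. Over its plateau the larch run reads 23.5 units per pre-initiator, the plateau monomer in chains divided by the loading, which under this rule is the kinetic chain length. The alder run reads lower, at 21.5. The larch loading lies nearer the flask's, so I used the larch value.

The border of the rule is the transfer agent. The flask holds 20.0 times as much of it as of pre-initiator, so dp falls far if the agent begins chains. But a restarted chain should keep eating free monomer, and the runs stall. I therefore kept pre-initiator as the limiting reagent of the chain count, though the readings do not show the number of chains.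

In the larch run, free monomer plus monomer in chains read 50.0% at 90.0 s, and the protic impurity charged is 50.0% of the free monomer. I booked that share as lost. For the flask I reckoned dp near 23.5, monomer in chains 11.8% and c 61.8%.

The forecast gave dp 5.5 (1.8 to 25) and c 62.3% (60% to 65%). Its chain count included chains from the transfer agent, “which is only a guess”, so its dp lies below mine.

The flask gave dp 24.3 and c 62.2%, by this scheme:

    free monomer + initiator → living end + monomer in chains (k = 5.10 M⁻¹ s⁻¹)
    free monomer + living end → monomer in chains + living end, rate k2*[living end]*[free monomer] (k = 18.0 M⁻¹ s⁻¹)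
    protic impurity + free monomer → quenched substrate (k = 0.740 M⁻¹ s⁻¹)
    pre-initiator → initiator (k = 0.280 s⁻¹)
    living end + transfer agent → dead chain (kL = 4.20 M⁻¹ s⁻¹)

At 2.00 min the flask held 0.00245 M of dead chain against 0.00245 M of pre-initiator charged, with 12.2% monomer in chains. The neighbouring flask took 0.3 mol% of pre-initiator, other charges unchanged. The same reckoning gave it 7.05% monomer in chains, dp near 23.5 and c near 57.0%. That neighbouring flask gave 7.56% monomer in chains, c 57.6% and dp 25.2.

(The runs are simulated with made-up constants, and the scatter is random.)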